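**Retrosynthetic overview**
1. Target 15 ⇐ tris-MOM ether 14 (MOM = methoxymethyl) ⇐ isoflavanone 12 by enolate hydroxylation at C3 with a chiral N-sulfonyloxaziridine; this sets the only stereocenter, on a ring-fixed enolate.
2. 12 ⇐ acetophenone 9 + aryl bromide 6 + CH2O in one flask: C3–C1' (Pd α-arylation), C2–C3 (aldol), then ring C closed by the C2 alkoxide oxygen O1 displacing fluoride at C8a (O1–C8a).
3. Enabling feature: in ring A the oxygens sit at C5, C7 and C8a (mutually meta) and the C4 ketone sits on C4a, ortho to C8a. A fluorine at C8a is therefore activated by the ortho carbonyl (charge of the σ-adduct on C4a/C4=O) and not deactivated by the C5/C7 alkoxy groups, and C3–H stays acidic for the later hydroxylation.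
4. 9 ⇐ 5-fluororesorcinol (Friedel–Crafts acetylation, MOM); 6 ⇐ 4-bromo-3-methoxyphenol (O-prenylation, aromatic Claisen rearrangement to the 1,1-dimethylallyl group, MOM).
5. Ring order: rings A and B are bought; ring C is the only ring made (step 6).

Key step: step 6

Remark: the face selectivity of the oxaziridine in step 7 is assigned by analogy with 8-alkoxy-2-substituted 1-tetralone enolates; if the first run shows the opposite sense, the antipodal reagent (from (1R)-10-camphorsulfonic acid) is used without other change.

**Step 1**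
Reactants: 1 4-bromo-3-methoxyphenol; 2 1-bromo-3-methylbut-2-ene (prenyl bromide)
Product: 3 1-bromo-2-methoxy-4-[(3-methylbut-2-en-1-yl)oxy]benzene
Conditions: K2CO3, acetone, reflux
Reagents that add atoms: none
Why: Williamson ether synthesis, in which the phenoxide displaces the primary allylic bromide by SN2 at oxygen; no stereocenter is formed.

**Step 2**
Reactants: 3 1-bromo-2-methoxy-4-[(3-methylbut-2-en-1-yl)oxy]benzene
Product: 5 4-bromo-5-methoxy-2-(2-methylbut-3-en-2-yl)phenol, via ortho-dienone 4 (not isolated)
Conditions: PhNEt2, 190 °C, sealed tube, Ar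
Reagents that add atoms: none
Why: Thermal aromatic Claisen rearrangement, whose [3,3] shift joins the dimethyl-substituted allyl terminus to the free ortho carbon para to the methoxy group (the other ortho carbon is flanked by OMe, the para carbon is blocked by Br), after which dienone 4 tautomerises to phenol 5; no stereocenter remains.

**Step 3**
Reactants: 5 4-bromo-5-methoxy-2-(2-methylbut-3-en-2-yl)phenol
Product: 6 1-bromo-2-methoxy-4-(methoxymethoxy)-5-(2-methylbut-3-en-2-yl)benzene
Conditions: MOMCl, K2CO3, DMF, 0 °C → rt
Reagents that add atoms: chloromethyl methyl ether (MOMCl), COCCl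
Why: O-alkylation of the hindered phenoxide with an α-chloro ether (Williamson type) should give the acetal, which survives the basic, organopalladium and enolate steps and leaves under mild acid at the end.

**Step 4**
Reactants: 7 5-fluorobenzene-1,3-diol
Product: 8 1-(2-fluoro-4,6-dihydroxyphenyl)ethan-1-one
Conditions: AcOH, BF3·OEt2, 85 °C
Reagents that add atoms: acetic acid, CC(=O)O
Why: BF3-promoted Friedel–Crafts C-acylation of a resorcinol, which should enter ortho to one hydroxyl and para to the other (the resacetophenone pattern) and so place the fluorine ortho to the new ketone, the product being deactivated against a second acylation.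

**Step 5**
Reactants: 8 1-(2-fluoro-4,6-dihydroxyphenyl)ethan-1-one
Product: 9 1-[2-fluoro-4,6-bis(methoxymethoxy)phenyl]ethan-1-one
Conditions: MOMCl (excess), K2CO3, acetone, reflux
Reagents that add atoms: chloromethyl methyl ether (MOMCl), COCCl
Why: Williamson-type O-alkylation, in which excess reagent at reflux should also alkylate the hydroxyl that is hydrogen-bonded to the ketone, while carbonate is too weak a nucleophile to attack the C–F bond.

**Step 6**
Reactants: 9 1-[2-fluoro-4,6-bis(methoxymethoxy)phenyl]ethan-1-one; 6 1-bromo-2-methoxy-4-(methoxymethoxy)-5-(2-methylbut-3-en-2-yl)benzene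
Product: 12 racemic 5,7-bis(methoxymethoxy)-3-[2-methoxy-4-(methoxymethoxy)-5-(2-methylbut-3-en-2-yl)phenyl]-2,3-dihydro-4H-chromen-4-one, via deoxybenzoin 10 (not isolated), via aldol adduct 11 (not isolated)
Conditions: Pd2(dba)3 (2.5 mol %), Xantphos (6 mol %), K3PO4 (3 equiv), toluene, 90 °C; then (CH2O)n (1.2 equiv), DMSO (2% H2O), 25 → 60 °C, Ar
Reagents that add atoms: formaldehyde (from paraformaldehyde), C=O
Why: Zerovalent palladium inserts into the C–Br bond of 6, the potassium enolate of 9 binds and reductive elimination gives deoxybenzoin 10 (Buchwald–Hartwig-type ketone α-arylation); after addition of paraformaldehyde and DMSO the enolate of 10 adds to formaldehyde (aldol) to give the primary alkoxide of 11, whose oxygen O1 attacks C8a of ring A, and loss of fluoride from the Meisenheimer adduct gives 12 (intramolecular SNAr). The closest known reaction types are the tandem aldol/SNAr and Michael/SNAr annulations of 2-fluoroaryl ketones and the alkoxide SNAr closure of 3-hydroxy-1-(2-fluoroaryl)propan-1-ones to chroman-4-ones, and each stage runs here on its usual substrate class, only telescoped. Ring C closes as a six-membered ring by addition–elimination at C8a (O1–C8a bond), the perpendicular approach of O1 being allowed by the two sp3 atoms C2 and C3 of the tether. C3 is formed racemic and stays enolisable, so no stereocontrol is needed here; it is set in step 7. The step needs mono-arylation, one hydroxymethylation, and cyclisation in place of dehydration: the ortho-methoxy aryl group and the bulk of ring A should block a second arylation, aldol addition and dehydration are reversible in the wet basic medium while fluoride loss is not, the enolate oxygen cannot reach C8a (that would be a four-membered ring), and fluorine is the only leaving group ortho to the C4 carbonyl, with the C5 and C7 alkoxy groups meta to C8a and so not deactivating.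

**Step 7**
Reactants: 12 racemic 5,7-bis(methoxymethoxy)-3-[2-methoxy-4-(methoxymethoxy)-5-(2-methylbut-3-en-2-yl)phenyl]-2,3-dihydro-4H-chromen-4-one
Product: 14 (3R)-3-hydroxy-5,7-bis(methoxymethoxy)-3-[2-methoxy-4-(methoxymethoxy)-5-(2-methylbut-3-en-2-yl)phenyl]-2,3-dihydro-4H-chromen-4-one, via sodium enolate 13 (not isolated)
Conditions: NaN(SiMe3)2, THF, –78 °C; (+)-[(8,8-dimethoxycamphoryl)sulfonyl]oxaziridine (from (1S)-10-camphorsulfonic acid), –78 → –40 °C; AcOH
Reagents that add atoms: (+)-[(8,8-dimethoxycamphoryl)sulfonyl]oxaziridine, CC1(C)[C@@H]2CC[C@]13CS(=O)(=O)N4O[C@@]34C2(OC)OC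
Why: Enolate α-hydroxylation with a chiral N-sulfonyloxaziridine: the tetrasubstituted sodium enolate 13 has a ring-fixed geometry, C3 attacks the oxaziridine oxygen in an SN2-type transfer, and the camphor skeleton (its methoxy groups binding sodium together with the enolate oxygen and the peri C5 alkoxy group) should leave one enolate face open, expected by the tetralone analogy to give the (R)-carbinol, after which C3 is quaternary and cannot epimerise.

**Step 8**
Reactants: 14 (3R)-3-hydroxy-5,7-bis(methoxymethoxy)-3-[2-methoxy-4-(methoxymethoxy)-5-(2-methylbut-3-en-2-yl)phenyl]-2,3-dihydro-4H-chromen-4-one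
Product: 15 (3R)-3,5,7-trihydroxy-3-[4-hydroxy-2-methoxy-5-(2-methylbut-3-en-2-yl)phenyl]-2,3-dihydro-4H-chromen-4-one
Conditions: HCl (1.25 M in MeOH), 40 °C
Reagents that add atoms: none
Why: Acid-catalysed acetal exchange (MOM ether cleavage) with methanol as acceptor should free the three phenols, while the tertiary benzylic C3–OH is kept because its ionisation is disfavoured by the adjacent C4 carbonyl, C3 has no α-hydrogen, and the mild temperature should spare the 1,1-dimethylallyl group from cyclisation onto the freed phenol.

**Compound list**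
1 | 4-bromo-3-methoxyphenol | COc1cc(O)ccc1Br | starting material
2 | 1-bromo-3-methylbut-2-ene (prenyl bromide) | CC(C)=CCBr | starting material
3 | 1-bromo-2-methoxy-4-[(3-methylbut-2-en-1-yl)oxy]benzene | COc1cc(OCC=C(C)C)ccc1Br | intermediate
4 | 4-bromo-3-methoxy-6-(2-methylbut-3-en-2-yl)cyclohexa-2,4-dien-1-one (racemic ortho-dienone, formed in the flask) | O=C1C=C(OC)C(Br)=CC1C(C)(C)C=C | intermediate
5 | 4-bromo-5-methoxy-2-(2-methylbut-3-en-2-yl)phenol | C=CC(C)(C)c1cc(Br)c(OC)cc1O | intermediate
6 | 1-bromo-2-methoxy-4-(methoxymethoxy)-5-(2-methylbut-3-en-2-yl)benzene | C=CC(C)(C)c1cc(Br)c(OC)cc1OCOC | intermediate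
7 | 5-fluorobenzene-1,3-diol | Oc1cc(O)cc(F)c1 | starting material
8 | 1-(2-fluoro-4,6-dihydroxyphenyl)ethan-1-one | CC(=O)c1c(O)cc(O)cc1F | intermediate
9 | 1-[2-fluoro-4,6-bis(methoxymethoxy)phenyl]ethan-1-one | CC(=O)c1c(F)cc(OCOC)cc1OCOC | intermediate
10 | 1-[2-fluoro-4,6-bis(methoxymethoxy)phenyl]-2-[2-methoxy-4-(methoxymethoxy)-5-(2-methylbut-3-en-2-yl)phenyl]ethan-1-one (deoxybenzoin, formed in the flask) | C=CC(C)(C)c1cc(CC(=O)c2c(F)cc(OCOC)cc2OCOC)c(OC)cc1OCOC | intermediate
11 | 1-[2-fluoro-4,6-bis(methoxymethoxy)phenyl]-3-hydroxy-2-[2-methoxy-4-(methoxymethoxy)-5-(2-methylbut-3-en-2-yl)phenyl]propan-1-one (racemic aldol adduct, formed in the flask) | C=CC(C)(C)c1cc(C(CO)C(=O)c2c(F)cc(OCOC)cc2OCOC)c(OC)cc1OCOC | intermediate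
12 | 5,7-bis(methoxymethoxy)-3-[2-methoxy-4-(methoxymethoxy)-5-(2-methylbut-3-en-2-yl)phenyl]-2,3-dihydro-4H-chromen-4-one (racemic) | C=CC(C)(C)c1cc(C2COc3cc(OCOC)cc(OCOC)c3C2=O)c(OC)cc1OCOC | intermediate
13 | sodium 5,7-bis(methoxymethoxy)-3-[2-methoxy-4-(methoxymethoxy)-5-(2-methylbut-3-en-2-yl)phenyl]-2H-chromen-4-olate (formed in the flask) | [Na+].[O-]C1=C(c2cc(C(C)(C)C=C)c(OCOC)cc2OC)COc2cc(OCOC)cc(OCOC)c21 | intermediate
14 | (3R)-3-hydroxy-5,7-bis(methoxymethoxy)-3-[2-methoxy-4-(methoxymethoxy)-5-(2-methylbut-3-en-2-yl)phenyl]-2,3-dihydro-4H-chromen-4-one | C=CC(C)(C)c1cc([C@@]2(O)COc3cc(OCOC)cc(OCOC)c3C2=O)c(OC)cc1OCOC | intermediate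
15 | (3R)-3,5,7-trihydroxy-3-[4-hydroxy-2-methoxy-5-(2-methylbut-3-en-2-yl)phenyl]-2,3-dihydro-4H-chromen-4-one | C=CC(C)(C)c1cc([C@@]2(O)COc3cc(O)cc(O)c3C2=O)c(OC)cc1O | target

**Step count and risks**
Total step count: 8. Longest linear sequence: 6 steps (1, 2, 3, 6, 7, 8).

Steps most likely to fail:

Step 6. What may go wrong: the aldol adduct may lose water faster than its alkoxide cyclises, and the 2-aryl enone formed may then be consumed by Michael addition of enolates (oligomers); a second hydroxymethylation is also possible. Fallback, setting out from 9 and 6: the arylation stage is run alone and 10 is isolated. Condensation of 10 with Me2NCH(OMe)2 (toluene, 100 °C) should give the enaminone F1. Aqueous KOH in DMSO (60 °C) should hydrolyse it to the hydroxymethylene ketone F2, whose enolate oxygen displaces the fluoride at C8a. This is the same O1–C8a closure, now through an all-sp2 tether that cannot dehydrate, as in chromone syntheses from 2-fluorobenzoyl enaminones, and should give the isoflavone F3. Conjugate reduction of F3 with LiBH(s-Bu)3 (THF, –78 °C) comes back to the route at 12.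

Step 7. What may go wrong: poor facial selectivity in the oxygen transfer to the 3-aryl enolate, or ring opening of the enolate by β-elimination of the C8a aryloxide. Fallback, setting out from 12: catalytic asymmetric aerobic hydroxylation under phase-transfer conditions (N-(9-anthracenylmethyl)cinchoninium bromide or its cinchonidinium pseudoenantiomer, whichever gives the (R) product, 50% aq KOH, toluene, O2, P(OEt)3, 0 °C). The chiral ammonium enolate should take up oxygen to give the (3R)-hydroperoxide F4, which the phosphite reduces in the flask. Ring opening is reversible under these conditions and the hydroxylated product is no longer enolisable. The route is rejoined at 14.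

Step 2. What may go wrong: further reaction of the product phenol at 190 °C (ene-type isomerisation of the side chain, or cyclisation of the phenol onto the alkene to a dihydrobenzofuran), or migration to the ortho carbon next to the methoxy group. Fallback, setting out from 1, builds the 1,1-dimethylallyl group without a sigmatropic step. Acylation of 1 with 2-bromo-2-methylpropanoyl bromide (Et3N, CH2Cl2) should give the 4-bromo-3-methoxyphenyl 2-bromo-2-methylpropanoate F5. AlCl3 (1,2-dichlorobenzene, heat) should close it by intramolecular Friedel–Crafts alkylation at the ortho carbon para to OMe to the 3,3-dimethylbenzofuran-2(3H)-one F6. Reduction with i-Bu2AlH (toluene, –78 °C) should give the lactol F7. Wittig methylenation (Ph3P=CH2, THF) of its open hydroxy-aldehyde form comes back to the route at 5.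

**Further compounds**
F1 | step 6 | (E)-3-(dimethylamino)-1-[2-fluoro-4,6-bis(methoxymethoxy)phenyl]-2-[2-methoxy-4-(methoxymethoxy)-5-(2-methylbut-3-en-2-yl)phenyl]prop-2-en-1-one | CN(C)/C=C(/C(=O)c1c(F)cc(OCOC)cc1OCOC)c1cc(C(C)(C)C=C)c(OCOC)cc1OC
F2 | step 6 | (Z)-1-[2-fluoro-4,6-bis(methoxymethoxy)phenyl]-3-hydroxy-2-[2-methoxy-4-(methoxymethoxy)-5-(2-methylbut-3-en-2-yl)phenyl]prop-2-en-1-one | O/C=C(\C(=O)c1c(F)cc(OCOC)cc1OCOC)c1cc(C(C)(C)C=C)c(OCOC)cc1OC
F3 | step 6 | 5,7-bis(methoxymethoxy)-3-[2-methoxy-4-(methoxymethoxy)-5-(2-methylbut-3-en-2-yl)phenyl]-4H-chromen-4-one | C=CC(C)(C)c1cc(-c2coc3cc(OCOC)cc(OCOC)c3c2=O)c(OC)cc1OCOC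
F4 | step 7 | (3R)-3-hydroperoxy-5,7-bis(methoxymethoxy)-3-[2-methoxy-4-(methoxymethoxy)-5-(2-methylbut-3-en-2-yl)phenyl]-2,3-dihydro-4H-chromen-4-one | C=CC(C)(C)c1cc([C@@]2(OO)COc3cc(OCOC)cc(OCOC)c3C2=O)c(OC)cc1OCOC
F5 | step 2 | 4-bromo-3-methoxyphenyl 2-bromo-2-methylpropanoate | COc1cc(OC(=O)C(C)(C)Br)ccc1Br
F6 | step 2 | 5-bromo-6-methoxy-3,3-dimethyl-1-benzofuran-2(3H)-one | COc1cc2OC(=O)C(C)(C)c2cc1Br
F7 | step 2 | 5-bromo-6-methoxy-3,3-dimethyl-2,3-dihydro-1-benzofuran-2-ol (racemic lactol) | COc1cc2OC(O)C(C)(C)c2cc1Br
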